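**Retrosynthetic overview**

1. Target 17 ⇐ O5 desilylation ⇐ bis-sulfation of O4 and O7 ⇐ ester reduction ⇐ O5-selective silylation of catechol 13 ⇐ Dakin oxidation ⇐ ortho-formylation at C5 of phenol 9.
2. Phenol 9 ⇐ dehydrogenative aromatization of 2,3-dibromocyclohexenone 8; the benzene ring is formed last.
3. Enone 8 ⇐ one-carbon ring expansion: dibromocarbene from 6 enters the C2=C4 enol ether bond of bromocyclopentene 5, forming C2–C3 and C3–C4 (cyclopentene → cyclohexenone, the only ring construction).
4. Enol ether 5 ⇐ 1,4-hydrosilylation of 2-bromoenone 3 ⇐ alpha-bromination of commercial enone ester 1.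
5. Feature (target numbering: C1 bears C7H2O, C2 and C3 bear Br, C4 the sulfated O, C5 the OH, C6 is CH): the strategy rests on C3 of the benzene ring being a brominated carbon lodged between brominated C2 and oxygenated C4, which is exactly the carbon a dibromocarbene supplies.

Key step: step 3

Remark: the target is drawn as the neutral bis(hydrogen sulfate); sulfate esters 16 and 17 would be handled as pyridinium or ammonium salts and are written in their neutral acid form, the free diacid being liberated only at the end by cold cation exchange.

**Route**

Step 1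
Reactants: 1 methyl 3-oxocyclopent-1-ene-1-carboxylate
Product: 3 methyl 2-bromo-3-oxocyclopent-1-ene-1-carboxylate, via trans-dibromide 2 (not isolated)
Conditions: Br2 (1.1 equiv), CH2Cl2, 0 °C → rt; then Et3N (1.5 equiv), 0 °C
Reagents that add atoms: bromine, BrBr
Why: Bromine addition across the enone alkene followed by E1cB loss of HBr (the C2–H alpha to the ketone is removed and the C1 bromide leaves) is the classical alpha-bromination of a cyclic enone and can place the bromine only on C2.

Step 2
Reactants: 3 methyl 2-bromo-3-oxocyclopent-1-ene-1-carboxylate; 4 triethylsilane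
Product: 5 methyl 2-bromo-3-(triethylsilyloxy)cyclopent-2-ene-1-carboxylate (racemic)
Conditions: RhCl(PPh3)3 (2 mol %), Et3SiH (1.3 equiv), THF, 50 °C
Reagents that add atoms: triethylsilane (4), CC[SiH](CC)CC
Why: Rhodium-catalysed 1,4-hydrosilylation of an enone with a monohydrosilane should put silicon on the more Lewis-basic ketone oxygen and hydride on the beta-carbon C1, so the enol ether double bond is fixed between C4 and the brominated C2, and the new C1 stereocenter forms as a racemate that is erased on aromatization.

Step 3
Reactants: 5 methyl 2-bromo-3-(triethylsilyloxy)cyclopent-2-ene-1-carboxylate; 6 bromoform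
Product: 8 methyl 2,3-dibromo-4-oxocyclohex-2-ene-1-carboxylate (racemic), via tribromobicyclohexane adduct 7 (not isolated)
Conditions: CHBr3 (3 equiv), KOtBu (2.5 equiv, added in portions), pentane, −30 °C → rt; filter; PhMe, 80 °C; aqueous work-up
Reagents that add atoms: bromoform (6), BrC(Br)Br
Why: Proposed new method: singlet dibromocarbene, released from bromoform by KOtBu, should add in a concerted [2+1] cheletropic fashion to the only alkene of 5, and adduct 7 should then open by disrotatory two-electron electrocyclic cleavage of the shared cyclopropane bond, pushed by the silyloxy oxygen and pulled by loss of the endo bromide, after which bromide removes the silyl group to leave enone 8. The closest known reaction type is the dihalocarbene ring expansion of 1-silyloxycyclopentenes to 2-halocyclohex-2-enones; what is untested is an enol ether already carrying bromine on its beta-carbon, whose lower nucleophilicity towards the electrophilic carbene should be offset by the oxygen donor and the tetrasubstituted alkene. The six-membered ring is closed by one-carbon ring expansion of the cyclopentene and not by cyclization: the carbene carbon becomes C3 and forms the C2–C3 and C3–C4 bonds while the old C2–C4 bond breaks. No lasting stereocenter is created, since C1 stays racemic and the diastereomers of 7 converge on 8. The step needs carbene addition to outrun deprotonation of the acidic C1–H, which is secured by keeping the far more acidic bromoform in excess over slowly added base at low temperature. The order ester carbon, CBr, CBr, C=O is fixed by connectivity because the carbene can only enter between the two alkene carbons.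

Step 4
Reactants: 8 methyl 2,3-dibromo-4-oxocyclohex-2-ene-1-carboxylate
Product: 9 methyl 2,3-dibromo-4-hydroxybenzoate
Conditions: DDQ (1.3 equiv), TsOH·H2O (cat.), 1,4-dioxane, 90 °C
Reagents that add atoms: none
Why: Quinone dehydrogenation of a cyclohexenone to a phenol should proceed by acid-catalysed enolization through the acidic C1–H (vinylogous beta-keto ester), hydride abstraction from the resulting cyclohexadienol by DDQ and proton loss, leaving both vinylic bromines in place and erasing the C1 stereocenter.

Step 5
Reactants: 9 methyl 2,3-dibromo-4-hydroxybenzoate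
Product: 11 methyl 2,3-dibromo-5-formyl-4-hydroxybenzoate, via hydroxymethyl phenol 10 (not isolated)
Conditions: MgCl2 (2 equiv), Et3N (4 equiv), (CH2O)n (6 equiv), MeCN, reflux; then aq. HCl
Reagents that add atoms: paraformaldehyde (formaldehyde), C=O
Why: In the magnesium-mediated ortho-formylation of phenols the magnesium phenoxide should direct formaldehyde to the only free ortho position C5 (C3 carries bromine) and the hydroxymethyl intermediate 10 should be oxidized by a second formaldehyde in an Oppenauer-type hydride transfer, a method that tolerates ortho-bromo and para-ester phenols.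

Step 6
Reactants: 11 methyl 2,3-dibromo-5-formyl-4-hydroxybenzoate
Product: 13 methyl 2,3-dibromo-4,5-dihydroxybenzoate, via aryl formate 12 (not isolated)
Conditions: Na2CO3·1.5H2O2 (1.5 equiv), THF/H2O, 0 °C → rt; then aq. HCl to pH 2
Reagents that add atoms: hydrogen peroxide (delivered as Na2CO3·1.5H2O2), OO
Why: In the Dakin oxidation hydroperoxide adds to the aldehyde, the aryl group migrates to oxygen with the help of the ortho phenoxide despite the bromine and ester substituents, and the formate 12 is hydrolysed in situ, while the mild carbonate base should spare the hindered methyl ester.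

Step 7
Reactants: 13 methyl 2,3-dibromo-4,5-dihydroxybenzoate
Product: 14 methyl 2,3-dibromo-4-hydroxy-5-(triisopropylsilyloxy)benzoate
Conditions: iPr3SiCl (1.05 equiv), Et3N (2.2 equiv), DMF, 0 °C → rt
Reagents that add atoms: chlorotriisopropylsilane, CC(C)[Si](Cl)(C(C)C)C(C)C
Why: Phenol silylation under equilibrating basic conditions should leave the bulky silyl group on O5, because O4 is flanked by the C3 bromine and is the more acidic oxygen (para to the ester, ortho to bromine), so it rests as the triethylammonium phenoxide while any O4 silyl ether can shift to O5 by O-to-O silyl migration.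

Step 8
Reactants: 14 methyl 2,3-dibromo-4-hydroxy-5-(triisopropylsilyloxy)benzoate
Product: 15 [2,3-dibromo-4-hydroxy-5-(triisopropylsilyloxy)phenyl]methanol
Conditions: iBu2AlH (4 equiv), CH2Cl2, −78 → 0 °C; aq. KNaC4H4O6
Reagents that add atoms: none
Why: iBu2AlH should reduce the methyl benzoate to the benzylic alcohol (ester reduction) after one equivalent is consumed by the phenol, with the aryl bromides and the aryl silyl ether inert at low temperature.

Step 9
Reactants: 15 [2,3-dibromo-4-hydroxy-5-(triisopropylsilyloxy)phenyl]methanol
Product: 16 [2,3-dibromo-4-(sulfooxy)-5-(triisopropylsilyloxy)phenyl]methyl hydrogen sulfate (handled as its bis(pyridinium) salt)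
Conditions: SO3·pyridine (6 equiv), DMF, 0 °C → rt; evaporate, triturate
Reagents that add atoms: sulfur trioxide–pyridine complex, [O-]S(=O)(=O)[n+]1ccccc1
Why: O-Sulfation of a phenol and a primary benzylic alcohol with an amine–SO3 complex is standard, and an excess of reagent in DMF at low temperature should cap O4 before the transient 4-hydroxybenzyl sulfate can ionize to a quinone methide, the aryl silyl ether being inert to the reagent.

Step 10
Reactants: 16 [2,3-dibromo-4-(sulfooxy)-5-(triisopropylsilyloxy)phenyl]methyl hydrogen sulfate
Product: 17 [2,3-dibromo-5-hydroxy-4-(sulfooxy)phenyl]methyl hydrogen sulfate (target)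
Conditions: NH4F (5 equiv), MeOH, rt; C18 desalting; cation-exchange resin (H+ form), H2O, 0 °C, lyophilize
Reagents that add atoms: none
Why: Fluoride desilylation should cleave the aryl Si–O bond under near-neutral conditions that leave both sulfate monoesters untouched, the freed O5 phenol is meta to the benzylic carbon and so cannot expel the benzylic sulfate through a quinone methide, and cold proton exchange then gives the neutral diacid.

**Compound list**

1 | methyl 3-oxocyclopent-1-ene-1-carboxylate | COC(=O)C1=CC(=O)CC1 | starting material
2 | methyl 1,2-dibromo-3-oxocyclopentane-1-carboxylate (racemic trans-dibromide) | COC(=O)C1(Br)CCC(=O)C1Br | intermediate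
3 | methyl 2-bromo-3-oxocyclopent-1-ene-1-carboxylate | COC(=O)C1=C(Br)C(=O)CC1 | intermediate
4 | triethylsilane | CC[SiH](CC)CC | starting material
5 | methyl 2-bromo-3-(triethylsilyloxy)cyclopent-2-ene-1-carboxylate (racemic) | COC(=O)C1CCC(O[Si](CC)(CC)CC)=C1Br | intermediate
6 | bromoform | BrC(Br)Br | starting material
7 | methyl 1,6,6-tribromo-5-(triethylsilyloxy)bicyclo[3.1.0]hexane-2-carboxylate (racemic, mixture of diastereomers) | COC(=O)C1CCC2(O[Si](CC)(CC)CC)C(Br)(Br)C12Br | intermediate
8 | methyl 2,3-dibromo-4-oxocyclohex-2-ene-1-carboxylate (racemic) | COC(=O)C1CCC(=O)C(Br)=C1Br | intermediate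
9 | methyl 2,3-dibromo-4-hydroxybenzoate | COC(=O)c1ccc(O)c(Br)c1Br | intermediate
10 | methyl 2,3-dibromo-4-hydroxy-5-(hydroxymethyl)benzoate | COC(=O)c1cc(CO)c(O)c(Br)c1Br | intermediate
11 | methyl 2,3-dibromo-5-formyl-4-hydroxybenzoate | COC(=O)c1cc(C=O)c(O)c(Br)c1Br | intermediate
12 | methyl 2,3-dibromo-5-(formyloxy)-4-hydroxybenzoate | COC(=O)c1cc(OC=O)c(O)c(Br)c1Br | intermediate
13 | methyl 2,3-dibromo-4,5-dihydroxybenzoate | COC(=O)c1cc(O)c(O)c(Br)c1Br | intermediate
14 | methyl 2,3-dibromo-4-hydroxy-5-(triisopropylsilyloxy)benzoate | COC(=O)c1cc(O[Si](C(C)C)(C(C)C)C(C)C)c(O)c(Br)c1Br | intermediate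
15 | [2,3-dibromo-4-hydroxy-5-(triisopropylsilyloxy)phenyl]methanol | OCc1cc(O[Si](C(C)C)(C(C)C)C(C)C)c(O)c(Br)c1Br | intermediate
16 | [2,3-dibromo-4-(sulfooxy)-5-(triisopropylsilyloxy)phenyl]methyl hydrogen sulfate | O=S(=O)(O)OCc1cc(O[Si](C(C)C)(C(C)C)C(C)C)c(OS(=O)(=O)O)c(Br)c1Br | intermediate
17 | [2,3-dibromo-5-hydroxy-4-(sulfooxy)phenyl]methyl hydrogen sulfate | O=S(=O)(O)OCc1cc(O)c(OS(=O)(=O)O)c(Br)c1Br | target

**Step count**

Total steps: 10. Longest linear sequence: 10 steps (from 1).

**Steps most likely to fail**

Step 3 (Proposed new method). Carbene transfer to the bromine-deactivated, tetrasubstituted enol ether may be too slow, so that base-induced deprotonation at C1 and silyl loss outrun cyclopropanation. The fallback uses the ring expansion only on an unhalogenated enol ether, its known substrate class, and brings in the C2 bromine by arene bromination; it sets out from 1 and comes back at 13. RhCl(PPh3)3-catalysed 1,4-hydrosilylation of 1 with 4 should give methyl 3-(triethylsilyloxy)cyclopent-2-ene-1-carboxylate F1. Dibromocarbene (6, KOtBu, pentane) should add to give methyl 6,6-dibromo-5-(triethylsilyloxy)bicyclo[3.1.0]hexane-2-carboxylate F2, which should open to methyl 3-bromo-4-oxocyclohex-2-ene-1-carboxylate F3. DDQ should aromatize this to methyl 3-bromo-4-hydroxybenzoate F4 (also an article of commerce). MgCl2/Et3N/(CH2O)n should formylate C5 through methyl 3-bromo-4-hydroxy-5-(hydroxymethyl)benzoate F5 to methyl 3-bromo-5-formyl-4-hydroxybenzoate F6. Dakin oxidation with Na2CO3·1.5H2O2 should pass through methyl 3-bromo-5-(formyloxy)-4-hydroxybenzoate F7 to methyl 3-bromo-4,5-dihydroxybenzoate F8. Br2 in AcOH should then brominate C2, para to the O5 hydroxyl and next to the existing bromine, which is the established site of the second bromination of 5-bromo-protocatechuic-type arenes, giving 13.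

Step 2. The vinylic C–Br bond may add oxidatively to rhodium and be reduced off, or hydride may be delivered in the 1,2 sense at the tetrasubstituted alkene. The fallback reduces before brominating; it sets out from 1 and comes back at 5. Enone 1 is hydrosilylated first to the silyl enol ether F1 described above. NBS in THF at −78 °C should brominate its enol ether carbon regiospecifically to give methyl 2-bromo-3-oxocyclopentane-1-carboxylate F9. Soft enolization with Et3SiOTf/Et3N in CH2Cl2 at −78 → 0 °C should then remove the most acidic, bromine-bearing alpha-hydrogen and give 5.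

Step 7. Silylation may occur at O4 instead of O5, or silyl equilibration between the two catechol oxygens may stay incomplete, giving a regioisomeric mixture. The fallback fixes the regiochemistry with a non-migrating alkyl group on the more acidic oxygen; it sets out from 13 and comes back at 14. PMBCl with NaHCO3 and NaI in DMF at 40 °C should alkylate the more acidic O4 monoanion to give methyl 2,3-dibromo-5-hydroxy-4-[(4-methoxybenzyl)oxy]benzoate F10. iPr3SiCl/imidazole in DMF should silylate the remaining O5 to give methyl 2,3-dibromo-4-[(4-methoxybenzyl)oxy]-5-(triisopropylsilyloxy)benzoate F11. TFA with anisole in CH2Cl2 at 0 °C should then remove the PMB group and give 14.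

**Further compounds**

F1 | step 3 | methyl 3-(triethylsilyloxy)cyclopent-2-ene-1-carboxylate (racemic) | COC(=O)C1CCC(O[Si](CC)(CC)CC)=C1
F2 | step 3 | methyl 6,6-dibromo-5-(triethylsilyloxy)bicyclo[3.1.0]hexane-2-carboxylate (racemic) | COC(=O)C1CCC2(O[Si](CC)(CC)CC)C1C2(Br)Br
F3 | step 3 | methyl 3-bromo-4-oxocyclohex-2-ene-1-carboxylate (racemic) | COC(=O)C1CCC(=O)C(Br)=C1
F4 | step 3 | methyl 3-bromo-4-hydroxybenzoate | COC(=O)c1ccc(O)c(Br)c1
F5 | step 3 | methyl 3-bromo-4-hydroxy-5-(hydroxymethyl)benzoate | COC(=O)c1cc(Br)c(O)c(CO)c1
F6 | step 3 | methyl 3-bromo-5-formyl-4-hydroxybenzoate | COC(=O)c1cc(Br)c(O)c(C=O)c1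
F7 | step 3 | methyl 3-bromo-5-(formyloxy)-4-hydroxybenzoate | COC(=O)c1cc(Br)c(O)c(OC=O)c1
F8 | step 3 | methyl 3-bromo-4,5-dihydroxybenzoate | COC(=O)c1cc(O)c(O)c(Br)c1
F9 | step 2 | methyl 2-bromo-3-oxocyclopentane-1-carboxylate (racemic) | COC(=O)C1CCC(=O)C1Br
F10 | step 7 | methyl 2,3-dibromo-5-hydroxy-4-[(4-methoxybenzyl)oxy]benzoate | COC(=O)c1cc(O)c(OCc2ccc(OC)cc2)c(Br)c1Br
F11 | step 7 | methyl 2,3-dibromo-4-[(4-methoxybenzyl)oxy]-5-(triisopropylsilyloxy)benzoate | COC(=O)c1cc(O[Si](C(C)C)(C(C)C)C(C)C)c(OCc2ccc(OC)cc2)c(Br)c1Br
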